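Cedar is elm's warmer neighbour, with the same charge and the same time.

- cedar: J 0.10 M; L 1.20 equiv; temperature 40 °C; time 8.0 min
- elm: J 0.10 M; L 1.20 equiv; temperature 25 °C; time 8.0 min

    J ⇌ X (K1 = 0.50, k1 = 0.0050 /s, Ea1 = 91.0 kJ/mol, ΔH1 = 19.0 kJ/mol)
    L → Z (k2 = 0.27 /s, Ea2 = 85.0 kJ/mol)
    X + Z → X.Z (k3 = 0.035 /M/s, Ea3 = 49.0 kJ/mol)
    J ⇌ G (K4 = 1.6, k4 = 0.023 /s, Ea4 = 75.0 kJ/mol, ΔH4 = −14.0 kJ/mol)
    L + X.Z ⇌ L.X.Z, settled at all times (K5 = 7.1 /M, ΔH5 = −52.0 kJ/mol)
    (constants at 25 °C)

* the flask that comes out highest in amount of X.Z, in percent of the J charged, or "all alike" when all lie within 1.5 percentage points (cedar / elm / all alike)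
* X.Z at the end, in percent of the J charged, cedar
* X.Z at the end, in percent of the J charged, elm

- what is said of X.Z includes L.X.Z
- at 25 °C the constants are as listed, elsewhere as the activation energies and enthalpies make them

- L turns into Z with a half-life of 2.57 s, far shorter than the 8.0 min, so I start Z at Zs = 0.120 M and leave L.X.Z out.
- In elm, J goes to G with constant 0.023 /s, faster than to X with constant a = 0.0050 /s, so I treat J, G and X as one pool P, starting at c = 0.10 M.
- Each X.Z takes one Z and one P, so Z − P stays at D = 0.0200 M.
- Let f be the share of P standing as X, and m the constant of X + Z. Then dP/dt = −κ·P·(P + D), with κ = m·f.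
- This rate integrates in closed form: P/c = D/(Zs·e^(κDt) − c). X.Z is what P has lost.
- My first guess for elm puts X at balance with J and G, with KX = X/J and KG = G/J, so f = KX/(1 + KX + KG) = 0.161. That gives 25.0% X.Z.
- That balance is the weak link. In elm, X falls back to J with b = 0.0100 /s, but Z also takes it at 0.00420 /s, which is not small beside b.
- So I reforge it with X in quasi-steady state: ρ = X/J = a/(b + m·Zs) = 0.352, and f = ρ/(1 + KG + ρ) = 0.119.
- Elm's working constant, the X + Z constant times the share of the pool standing as X, is then κ = 0.00417 /M/s. It gives 19.7% X.Z.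
- In cedar, m grows 2.6 times to 0.0902 /M/s. The energies carry a to 0.0290 /s, KX to 0.722 and KG to 1.22.
- The same steps give cedar ρ = 0.569, f = 0.204 and κ = 0.0184 /M/s. I commit to 53.7% X.Z, above elm.
- The forecast names cedar, with 55% (50% to 60%) for cedar and 20.5% (18% to 23%) for elm. It holds that “J and G act as one pool feeding X”. My numbers lie a little below its own.
- The simulation gives cedar highest, with 54.8% in cedar and 19.3% in elm. The forecast stands.
- Part of what holds elm at 19.3% X.Z is the falling back of X to J, acting together with the time given: with that falling back struck out, elm gives 35.9%, and left until 80.0 min it gives 77.6%. The further flask is elm read at 30 min: elm's κ puts X.Z at 49.3%, and that flask reads 51.0%.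

The numbers were chosen freely; the run is a simulation.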